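**Retrosynthetic overview**
1. Target 8 ⇒ phenol 7: the C4–OMe bond, which carries the only stereocentre, is made last by an enantioselective para-methoxylative dearomatisation.
2. Phenol 7 ⇒ bromophenol 2 + alkenylboronate 6 (Suzuki–Miyaura; fixes the trisubstituted E-olefin).
3. 2 ⇒ salicylaldehyde 1 (Wittig ethylidenation); 6 ⇒ arylpropyne 5 (Cu-catalysed syn-hydroboration) ⇒ 4-iodoveratrole 3 + propyne 4 (Sonogashira).
4. Rings: both six-membered rings are bought as benzenes; no ring is built, and the cyclohexadienone arises in the final step from the phenol ring.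

**Assumptions**
- Compounds 1, 3 and 4 (propyne as a THF solution) are bought.
- The chiral iodine(III) reagent I* of step 5 is made separately (2-iodoresorcinol, ethyl (S)-lactate with Mitsunobu inversion, mesitylamine, then NaBO3/AcOH), is recovered as its iodoarene, and is not counted as a route step.
- The facial sense of I* cannot be predicted with confidence; the (R,R)-form is written, and the (S,S)-antipode is used if the first run gives the (4R)-dienone (checked by chiral HPLC/ECD against natural material).

Reagent I*: 2-(diacetoxy-λ3-iodanyl)-1,3-bis{[(2R)-1-oxo-1-(2,4,6-trimethylanilino)propan-2-yl]oxy}benzene, C[C@@H](Oc1cccc(O[C@H](C)C(=O)Nc2c(C)cc(C)cc2C)c1I(OC(C)=O)OC(C)=O)C(=O)Nc1c(C)cc(C)cc1C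

**Route**

Step 1
Reactants: 1 5-bromo-2-hydroxy-4-methoxybenzaldehyde
Product: 2 4-bromo-5-methoxy-2-[(E)-prop-1-en-1-yl]phenol
Conditions: EtPPh3Br (2.3 equiv), KOt-Bu (2.4 equiv), THF, 0 °C → rt
Reagents that add atoms: ethyltriphenylphosphonium bromide, CC[P+](c1ccccc1)(c1ccccc1)c1ccccc1.[Br-]
Why: Wittig olefination; the ortho-phenoxide of a salicylaldehyde is expected to favour the E-alkene even with a non-stabilised ylide (stereochemical drift of the oxido-oxaphosphetane), and the aryl bromide is inert to ylide and KOt-Bu at room temperature.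

Step 2
Reactants: 3 4-iodo-1,2-dimethoxybenzene; 4 propyne
Product: 5 1,2-dimethoxy-4-(prop-1-yn-1-yl)benzene
Conditions: propyne (1 M in THF, 2 equiv), PdCl2(PPh3)2 (2 mol %), CuI (4 mol %), Et3N, rt, sealed flask
Reagents that add atoms: none
Why: Sonogashira coupling; the aryl iodide reacts at room temperature, so the volatile alkyne is handled as a solution in a closed vessel.

Step 3
Reactants: 5 1,2-dimethoxy-4-(prop-1-yn-1-yl)benzene
Product: 6 2-[(Z)-1-(3,4-dimethoxyphenyl)prop-1-en-2-yl]-4,4,5,5-tetramethyl-1,3,2-dioxaborolane (aryl trans to boron)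
Conditions: B2pin2 (1.1 equiv), CuCl (5 mol %), P(p-tol)3 (6 mol %), NaOt-Bu (15 mol %), MeOH (2 equiv), THF, rt
Reagents that add atoms: bis(pinacolato)diboron, CC1(C)OB(OC1(C)C)B1OC(C)(C)C(C)(C)O1
Why: Copper-catalysed formal hydroboration; syn-borylcupration puts Cu on the aryl-bearing carbon and boron on the methyl-bearing carbon, and protonolysis by MeOH with retention gives net syn H–B addition, so the aryl group ends up trans to boron.

Step 4
Reactants: 2 4-bromo-5-methoxy-2-[(E)-prop-1-en-1-yl]phenol; 6 2-[(Z)-1-(3,4-dimethoxyphenyl)prop-1-en-2-yl]-4,4,5,5-tetramethyl-1,3,2-dioxaborolane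
Product: 7 4-[(E)-1-(3,4-dimethoxyphenyl)prop-1-en-2-yl]-5-methoxy-2-[(E)-prop-1-en-1-yl]phenol
Conditions: Pd(OAc)2 (3 mol %), SPhos (6 mol %), K3PO4 (3 equiv), 1,4-dioxane/H2O (5:1), degassed, 80 °C
Reagents that add atoms: none
Why: Suzuki–Miyaura coupling with retention of alkene geometry (aryl trans to boron becomes aryl trans to the phenol ring, the E-olefin of the target); the SPhos–Pd catalyst handles electron-rich bromophenoxides and hindered alkenylboronates, and the free phenol and propenyl group are tolerated.

Step 5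
Reactants: 7 4-[(E)-1-(3,4-dimethoxyphenyl)prop-1-en-2-yl]-5-methoxy-2-[(E)-prop-1-en-1-yl]phenol
Product: 8 (4S)-4-[(E)-1-(3,4-dimethoxyphenyl)prop-1-en-2-yl]-4,5-dimethoxy-2-[(E)-prop-1-en-1-yl]cyclohexa-2,5-dien-1-one (target)
Conditions: I* (1.1 equiv), MeOH/CH2Cl2 (1:4), 0.02 M, −60 → −40 °C; cold aq. NaHCO3 quench
Reagents that add atoms: methanol, CO
Why: Proposed new method: reagent-controlled enantioselective para-methoxylative oxidative dearomatisation of a 4-alkenylphenol – phenol 7 exchanges onto iodine(III) of I* (fast for phenols at −60 °C, while the two electron-rich alkenes are inert to an unactivated ArI(OAc)2), the folded, hydrogen-bonded lactamide arms block one face of the bound phenoxide and hold MeOH over the other, and MeOH attacks C4 in an associative SN2′-type displacement of the iodoarene (CH2Cl2-rich, non-ionising medium, no free phenoxenium ion), which forms the C4–OMe bond and sets the (S)-centre; attack at the ring carbon rather than at the remote benzylic carbon is expected because the α-methyl/ortho-OMe clash twists the side-chain alkene out of conjugation and ring attack gives a vinylogous ester; the closest known reaction types are the racemic PhI(OAc)2/MeOH conversion of para-substituted phenols into 4-methoxycyclohexa-2,5-dienones and the chiral aryl-iodine(III) spirolactonising and hydroxylative dearomatisations of phenols.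

**Compound list**
1 | 5-bromo-2-hydroxy-4-methoxybenzaldehyde | O=Cc1cc(Br)c(OC)cc1O | starting material
2 | 4-bromo-5-methoxy-2-[(E)-prop-1-en-1-yl]phenol | C/C=C/c1cc(Br)c(OC)cc1O | intermediate
3 | 4-iodo-1,2-dimethoxybenzene | COc1ccc(I)cc1OC | starting material
4 | propyne | CC#C | starting material
5 | 1,2-dimethoxy-4-(prop-1-yn-1-yl)benzene | CC#Cc1ccc(OC)c(OC)c1 | intermediate
6 | 2-[(Z)-1-(3,4-dimethoxyphenyl)prop-1-en-2-yl]-4,4,5,5-tetramethyl-1,3,2-dioxaborolane | CC1(C)OB(/C(C)=C/c2ccc(OC)c(OC)c2)OC1(C)C | intermediate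
7 | 4-[(E)-1-(3,4-dimethoxyphenyl)prop-1-en-2-yl]-5-methoxy-2-[(E)-prop-1-en-1-yl]phenol | C/C=C/c1cc(/C(C)=C/c2ccc(OC)c(OC)c2)c(OC)cc1O | intermediate
8 | (4S)-4-[(E)-1-(3,4-dimethoxyphenyl)prop-1-en-2-yl]-4,5-dimethoxy-2-[(E)-prop-1-en-1-yl]cyclohexa-2,5-dien-1-one | C/C=C/C1=C[C@](OC)(/C(C)=C/c2ccc(OC)c(OC)c2)C(OC)=CC1=O | target

**Step count**
Total steps: 5. Longest linear sequence: 4 (steps 2 → 3 → 4 → 5).

**Three steps most likely to fail**

Step 5 (the proposed new step). The risks are modest enantioselectivity, methanol capture at the remote benzylic carbon (extended quinone methide) or at an ortho position, and acid lability of the doubly allylic tertiary ether (keep the work-up basic, use deactivated silica). The fallback uses known chemistry and sets out from 7. Oxidation with PhI(OAc)2 in MeOH at 0 °C, the standard para-quinol ether formation, gives racemic 4-[(E)-1-(3,4-dimethoxyphenyl)prop-1-en-2-yl]-4,5-dimethoxy-2-[(E)-prop-1-en-1-yl]cyclohexa-2,5-dien-1-one F1. Preparative chiral SFC on an amylose carbamate phase separates F1 into 8 and the unwanted (4R)-4-[(E)-1-(3,4-dimethoxyphenyl)prop-1-en-2-yl]-4,5-dimethoxy-2-[(E)-prop-1-en-1-yl]cyclohexa-2,5-dien-1-one F2. The route is rejoined at 8. This fallback answers a failure of enantiocontrol only; it does not help if ring-C4 attack itself fails.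

Step 4. The bromide of 2 sits para to a phenoxide, which slows oxidative addition, and 2 carries a propenyl group that can enter Heck-type side reactions. The fallback changes the order of events and sets out from 1. Aldehyde 1 is coupled with 6 (Pd(OAc)2/SPhos, K3PO4, dioxane/H2O) while the ring still carries the electron-withdrawing formyl group and no propenyl group, giving 5-[(E)-1-(3,4-dimethoxyphenyl)prop-1-en-2-yl]-2-hydroxy-4-methoxybenzaldehyde F3. Wittig ethylidenation of F3 (EtPPh3Br, KOt-Bu, THF) then gives 7, where the route is rejoined; compound 2 is bypassed.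

Step 1. A non-stabilised ylide may give an E/Z mixture that is hard to separate, and the aldehyde is deactivated as its phenoxide. The fallback replaces kinetic olefination by addition–elimination under thermodynamic control and sets out from 1. EtMgBr (3 equiv, THF, 0 °C) adds to the aldehyde to give racemic 4-bromo-2-(1-hydroxypropyl)-5-methoxyphenol F4. Acid-catalysed dehydration of F4 (cat. TsOH, toluene, 80 °C, high dilution) through the benzylic cation/o-quinone methide gives the conjugated E-alkene 2, where the route is rejoined.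

**Further compounds**
F1 | step 5 | racemic 4-[(E)-1-(3,4-dimethoxyphenyl)prop-1-en-2-yl]-4,5-dimethoxy-2-[(E)-prop-1-en-1-yl]cyclohexa-2,5-dien-1-one | C/C=C/C1=CC(OC)(/C(C)=C/c2ccc(OC)c(OC)c2)C(OC)=CC1=O
F2 | step 5 | (4R)-4-[(E)-1-(3,4-dimethoxyphenyl)prop-1-en-2-yl]-4,5-dimethoxy-2-[(E)-prop-1-en-1-yl]cyclohexa-2,5-dien-1-one | C/C=C/C1=C[C@@](OC)(/C(C)=C/c2ccc(OC)c(OC)c2)C(OC)=CC1=O
F3 | step 4 | 5-[(E)-1-(3,4-dimethoxyphenyl)prop-1-en-2-yl]-2-hydroxy-4-methoxybenzaldehyde | O=Cc1cc(/C(C)=C/c2ccc(OC)c(OC)c2)c(OC)cc1O
F4 | step 1 | racemic 4-bromo-2-(1-hydroxypropyl)-5-methoxyphenol | CCC(O)c1cc(Br)c(OC)cc1O
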